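Take the growth constant times the initiator fraction, over the side-step constant: 68.8% of the charge in west, the chain ceiling G.

    free monomer + monomer in chains → side product (k1 = 0.064 M⁻¹ min⁻¹, Ea1 = 57.0 kJ mol⁻¹)
    free monomer + living end → monomer in chains + living end, rate k2*[living end]*[free monomer] (k2 = 2.2 M⁻¹ min⁻¹, Ea2 = 63.0 kJ mol⁻¹)
    free monomer + initiator → living end + monomer in chains (k3 = 0.053 M⁻¹ min⁻¹, Ea3 = 53.0 kJ mol⁻¹)
    2 free monomer → self-condensation product (k4 = 2.1 × 10⁻⁴ M⁻¹ min⁻¹, Ea4 = 76.0 kJ mol⁻¹)
    (constants at 20 °C)

all flasks: free monomer 2.0 M; initiator 2 mol%; time 15 min
- south: temperature 30 °C
- west: temperature 20 °C
- south-east: temperature 40 °C

- a species is counted by the free monomer in it: one self-condensation product or side product counts as two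
- a step written with two of one species runs at k times the square of its concentration and takes two of it each time
- the list of constants is for 20 °C, to be carried to other temperatures by the activation energies

* which of the two there is more of at the end, counted by the free monomer in each, south (monomer in chains / side product)
* which of the two there is more of at the end, counted by the free monomer in each, west (monomer in chains / side product)
* which of the two there is more of at the end, counted by the free monomer in each, south-east (monomer in chains / side product)
* amount of monomer in chains at the end, in percent of the free monomer charged, south
* amount of monomer in chains at the end, in percent of the free monomer charged, west
* amount of monomer in chains at the end, in percent of the free monomer charged, south-east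

Work in fractions of the charge. Growth and the side step both carry free monomer, so divide it out. With every initiator a living end, chains u gain in proportion to G − u, and free monomer falls in proportion to G + u. The concentration cancels from G. Join the two ends: early, conversion c equals u; late, u stalls at G. The integral is c = 2G·ln(G/(G − u)) − u.

Test u at 0.5 of the charge. That demands 129% conversion, more than the charge holds. So in west, once spent, side product leads. Growth has the higher activation energy, by 6.00 kJ mol⁻¹, so heat raises G above its west value, and the test demands less in south and south-east. Take the same verdict to those two as an estimate, on a thinner margin.

Is one number enough? No, because G counts ends that do not yet exist. Initiation and the side step run on the same free monomer, so set the stall at 75.0% of the ceiling. Roughly 31.7% of the initiator then remains. The working ceiling falls to 46.9%, and chains reach 35.2% at 94.8% conversion. Commit to about that for a spent flask at the west temperature.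

G carries no clock. In west, growth has a half-life of 7.88 min even with every end present, and initiator takes 6.54 min to halve at the charged free monomer. So expect west unfinished at 15 min, with chains lower. Its leader stays open here.

The forecast gives side product, side product and side product for south, west and south-east, with chains at 36%, 26% and 38%, and says “side product outweighs chains at all three temperatures”.

The simulation gives chains 36.0% against side product 57.4% in south, 26.3% against 31.8% in west, and 38.0% against 60.6% in south-east. Ten times the time leaves south-east at rest, at 38.0%. South gains 1.3 percentage points and reaches 37.3%. West is the flask still moving: it holds 41.2% free monomer at 15.0 min, and by 150 min it holds 0% with chains at 36.4%. Each long value lies below the working ceiling reckoned for west.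

Now take south with 0.80 M free monomer. G is unchanged, and each step runs on two concentrations, so the path stays and the clock stretches: its 15 min matches south at 6.00 min. That moment comes before half of the time in south. South holds 28.5% chains at 7.50 min, and 35.1% free monomer at 7.50 min. So expect fewer chains and more free monomer than these. Computed, that flask holds 24.5% chains and 48% free monomer.

Its constants were drawn at random within sensible limits; the rest is arithmetic.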